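## Retrosynthetic overview

1. Target 8 ⇒ cyclohexene mono-ether 7 by opening the bridging ether (C-3'–O bond); forward, this is a Markovnikov hydroalkoxylation.
2. 7 ⇒ two identical C15 halves by a cationic [4+2] disconnection (bonds C-b–C-4' and C-a–C-1', plus O–CMe2): E-dienol 6 as the 4π partner and ring-opened allyl cation 5 as the 2π partner, held in one ion pair with a chiral phosphoramide anion.
3. 5 and 6 ⇒ N-methylflindersine 4 by acid ionisation of its pyran C–O bond (5) and loss of a methyl proton from 5 (6).
4. 4 ⇒ 4-hydroxy-1-methylquinolin-2(1H)-one 1 + 3-methylbut-2-enal 2 (Knoevenagel to quinone methide 3, then oxa-6π ring closure).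
5. Ring order: pyran of 4 (opened again in step 2) → cyclohexene together with trans-fused pyran ring A → bridging pyran ring B.

Atom labels used in the names: C-a carries the CMe2–O group, C-b carries quinolinone A, C-c carries quinolinone B. C-1' to C-4' are the dienyl carbons of the B half (C-1' = C-c, C-3' carries the methyl group).

Assumption 1: the acid enantiomer that gives the drawn configuration in step 2 is chosen by trial; the sense of induction has to be confirmed (X-ray or ECD).

Assumption 2: the route has only two steps, so step 2, which can fail in two independent ways, is entered twice in the risk list.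

## Route

Step 1
Reactants: 1 4-hydroxy-1-methylquinolin-2(1H)-one; 2 3-methylbut-2-enal (1.5 equiv)
Product: 4 N-methylflindersine (2,2,6-trimethyl-2H-pyrano[3,2-c]quinolin-5(6H)-one), via quinone methide 3 (not isolated)
Conditions: pyridine, MgSO4, 90 °C, 4 h (stopped at full conversion of 1)
Reagents that add atoms: 3-methylbut-2-enal (compound 2), CC(C)=CC=O
Why: Knoevenagel condensation at C-3 of the vinylogous acid gives 1-oxatriene 3, which closes by oxa-6π electrocyclisation to the 2H-pyran (formal [3+3] annulation); no stereocentre is formed.

Step 2
Reactants: 4 N-methylflindersine (two molecules, one for each half)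
Product: 8 (aR,bS,cS,3'R)-trans-fused N-methylflindersine dimer (target), via allyl cation 5 (not isolated), via dienol 6 (not isolated), via cycloadduct 7 (not isolated)
Conditions: 3,3'-bis(2,4,6-triisopropylphenyl)-1,1'-binaphthalene-2,2'-diyl N-(trifluoromethanesulfonyl)phosphoramide, C51H57F3NO5PS (10 mol%, enantiomer giving 8), 5 Å MS, PhCF3 (0.3 M), 45 °C, 48 h; then TfOH (10 mol%), 45 °C, 2 h, same flask
Reagents that add atoms: none
Why: Proposed new method: the strong chiral acid protonates the pyran oxygen of 4 and ionises its tertiary allylic C–O bond (the leaving group is the acidic 4-hydroxyquinolinone, pKa about 6) to the ring-opened 1,1-dimethylallyl cation 5, which is paired with the chiral phosphoramide anion and relaxes from its cisoid to its transoid (E) form through its O-protonated quinone methide resonance form; loss of a methyl proton from transoid 5 gives E-dienol 6, whose 4-OH hydrogen-bonds to the same anion, so that 6 (4π, nucleophilic at C-4') and a second cation 5 (2π, electrophilic at C-b) combine in an asynchronous cationic Diels–Alder reaction inside one chiral ion pair; the transoid cation sets H-a/H-b trans, the endo position of the CMe2 cation terminus under the E-diene sets quinolinone B at C-c cis to the CMe2 group at C-a, the anion selects the face and so the absolute configuration, the CMe2 cation is caught by the neighbouring 4-O to close trans-fused pyran ring A (7), and the Markovnikov hydroalkoxylation of the ring alkene by the second 4-OH (completed by TfOH) can only take place on the face that carries quinolinone B, which sets C-3'; the closest known reaction types are the racemic heat- or acid-induced dimerisation of 2H-pyranoquinolinones, chiral Brønsted acid catalysed [4+2] reactions of ortho-quinone methides with ortho-hydroxystyrenes, and counteranion-directed cationic Diels–Alder reactions of allyl cations.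

## Compound list

1 | 4-hydroxy-1-methylquinolin-2(1H)-one | Cn1c(=O)cc(O)c2ccccc21 | starting material
2 | 3-methylbut-2-enal | CC(C)=CC=O | starting material
3 | (E)-1-methyl-3-(3-methylbut-2-en-1-ylidene)quinoline-2,4(1H,3H)-dione (ortho-quinone methide) | CN1C(=O)/C(=C/C=C(C)C)C(=O)c2ccccc21 | intermediate (not isolated)
4 | N-methylflindersine, 2,2,6-trimethyl-2H-pyrano[3,2-c]quinolin-5(6H)-one | Cn1c(=O)c2c(c3ccccc31)OC(C)(C)C=C2 | intermediate (isolated)
5 | (E)-4-(4-hydroxy-1-methyl-2-oxo-1,2-dihydroquinolin-3-yl)-2-methylbut-3-en-2-ylium (ring-opened 1,1-dimethylallyl cation of 4; counter-ion is the chiral phosphoramide anion) | Cn1c(=O)c(/C=C/[C+](C)C)c(O)c2ccccc21 | intermediate (not isolated)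
6 | (E)-4-hydroxy-1-methyl-3-(3-methylbuta-1,3-dien-1-yl)quinolin-2(1H)-one | Cn1c(=O)c(/C=C/C(C)=C)c(O)c2ccccc21 | intermediate (not isolated)
7 | (aR,bS,cS)-cycloadduct: 2,2-dimethylpyrano[3,2-c]quinolinone (unit A) trans-fused at C-a/C-b (H-a and H-b anti) to a cyclohexene with the alkene at C-2'=C-3' (methyl on C-3'); C-c carries a 4-hydroxy-1-methyl-2-oxo-1,2-dihydroquinolin-3-yl group (unit B) cis to the CMe2 group on C-a | Cn1c(=O)c2c(c3ccccc31)OC(C)(C)[C@@H]1[C@@H]2CC(C)=C[C@@H]1c1c(O)c3ccccc3n(C)c1=O | intermediate (not isolated)
8 | (aR,bS,cS,3'R)-dimer of N-methylflindersine: as 7, with the 4-O of unit B bonded to C-3' (pyran ring B bridging C-c and C-3' as a 2-oxabicyclo[3.3.1]nonane; 3'-methyl on the face of H-a and H-c); C30H30N2O4 | Cn1c(=O)c2c(c3ccccc31)OC(C)(C)[C@@H]1[C@@H]2C[C@@]2(C)C[C@@H]1c1c(c3ccccc3n(C)c1=O)O2 | target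

## Step count and risks

Total step count: 2. Longest linear sequence: 2 (1 → 4 → 8).

**Risk 1 – step 2, stereocontrol.** The ion-paired [4+2] is untested. It may give low ee, or cis-fused diastereomers if the cisoid cation reacts before it relaxes. The fallback sets out from 4 and gives up catalyst control in favour of resolution. Compound 4 is dimerised with TfOH alone (10 mol%, PhCF3, 45 °C), which runs the same cationic cascade without chiral information. The trans-fused dimer is freed from minor diastereomers by chromatography and crystallisation and is then a 1:1 mixture of 8 and its mirror image, the (aS,bR,cR,3'S)-dimer F1. Preparative supercritical-fluid chromatography on an amylose tris(3,5-dimethylphenylcarbamate) phase separates the two, and the wanted antipode is identified by ECD or X-ray. The fallback comes back to the route at 8.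

**Risk 2 – step 2, unmasking of the two partners from 4.** The acid may instead protonate the pyran alkene at C-a, the cisoid cation may simply return to 4, or the cation may react as an oxa-diene. The fallback sets out from 1 and builds the E-dienol without any ring opening. Compound 1 is iodinated with N-iodosuccinimide (MeCN, rt) to 4-hydroxy-3-iodo-1-methylquinolin-2(1H)-one F2. Separately, 2-methylbut-1-en-3-yne is hydroborated with pinacolborane (Cp2Zr(H)Cl 5 mol%, Et3N, 40 °C) to (E)-4,4,5,5-tetramethyl-2-(3-methylbuta-1,3-dien-1-yl)-1,3,2-dioxaborolane F3. Suzuki–Miyaura coupling of F2 with F3 (PdCl2(dppf), dppf = 1,1'-bis(diphenylphosphino)ferrocene, K3PO4, dioxane/H2O, 60 °C) gives the E-dienol, which stays open in the basic medium and is isolated after cold neutral work-up. The fallback comes back to the route at 6. Compound 6 is then treated with the N-triflylphosphoramide C51H57F3NO5PS (the enantiomer that delivers 8) at −20 to 0 °C, followed by TfOH. Protonation of E-6 at C-4' gives the transoid cation 5 directly, so the same cascade runs from 6 through 5 and 7 to 8 at low temperature, which should also help the trans/cis ratio.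

**Risk 3 – step 1.** Prolonged heating in pyridine starts racemic dimerisation of 4, and the aldehyde self-condenses. The fallback sets out from 1 and reaches 4 by prenylation followed by oxidative cyclisation. Compound 1 is C-prenylated with 3-methylbut-2-en-1-yl acetate (Pd(PPh3)4 5 mol%, Et3N, THF, 50 °C; any O-allyl product re-ionises and ends on carbon) to 4-hydroxy-1-methyl-3-(3-methylbut-2-en-1-yl)quinolin-2(1H)-one F4. DDQ (2,3-dichloro-5,6-dicyano-1,4-benzoquinone, 1.1 equiv, toluene, 80 °C) abstracts hydride from the benzylic-allylic CH2 to give 3, which closes by oxa-6π electrocyclisation. The fallback comes back to the route at 4.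

Further compounds
F1 | step 2 | (aS,bR,cR,3'S)-dimer of N-methylflindersine, mirror image of 8 | Cn1c(=O)c2c(c3ccccc31)OC(C)(C)[C@H]1[C@H]2C[C@]2(C)C[C@H]1c1c(c3ccccc3n(C)c1=O)O2
F2 | step 2 | 4-hydroxy-3-iodo-1-methylquinolin-2(1H)-one | Cn1c(=O)c(I)c(O)c2ccccc21
F3 | step 2 | (E)-4,4,5,5-tetramethyl-2-(3-methylbuta-1,3-dien-1-yl)-1,3,2-dioxaborolane | CC(=C)/C=C/B1OC(C)(C)C(C)(C)O1
F4 | step 1 | 4-hydroxy-1-methyl-3-(3-methylbut-2-en-1-yl)quinolin-2(1H)-one | Cn1c(=O)c(CC=C(C)C)c(O)c2ccccc21
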